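**The leftover.** What stands unused at the end of the blue run is D, 80.8% at 12.0 min after 82.3% at 8.00 min, so I read E, the limiting reagent charged at 0.25 equiv, as used up there.

| flask | D | E | remark | time |
|---|---|---|---|---|
| blue | 20 mM | 0.25 equiv | run made earlier |  |
| flask | 20 mM | 0.500 equiv |  | 40 min |

- blue (time / min: J / %, D / %): 1.00: 5.9, 96.4; 1.33: 5.4, 94.8; 2.00: 7.1, 92.3; 3.00: 8.6, 88.8; 5.00: 8.0, 84.1; 8.00: 12.5, 82.3; 12.0: 12.6, 80.8

(each reading ± 1 percentage point)

- in percentages every species weighs as the D in it: one Q counts as two
- for J the X are counted in
- as a solid, counted per litre of solution: X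
- steps thought possible: D + E -> J; E + J -> L; D + J -> Q; X <-> J

- equivalents of E to D, everything else as given, that leave most J at 40 min
- the amount of J then, in percent of the D charged
- the amount of J with the amounts as given

**Turnover number.** I count D lost per E charged, the turnover number, and get 0.768. An E that makes J turns over one D, while an E that makes L turns over none, so the gap below one is the part of E that went on to L, Q aside.

**My reckoning.** Held at 0.500 equiv, this number stops D at 61.6%. The blue share of lost D found as J, 0.656, then gives 25.2%. But that share read 0.768 at 3.00 min, so it seems to fall, within a wide scatter. So I trust this number for D more than for J, and I commit to J in this flask below that figure.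

**The forecast.** It says 16%, and at best 16.5% at 0.6 equiv, on the ground that “J follows the stoichiometric curve”. Its D of 67 stands above mine.

**The result.** At 0.500 equiv the flask gives J 20.9% with D at 62.3%, and the best J is 26.9% at 1.08 equiv. Its turnover number, D lost per E charged at 0.500 equiv, is 0.754.

    D + E → J (k = 0.170 L mol⁻¹ s⁻¹)
    E + J → L (k = 0.950 L mol⁻¹ s⁻¹)
    D + J → Q (k = 0.0140 L mol⁻¹ s⁻¹)
    X ⇌ J, rate k4*(cs4 - [J]) while solid is left; crystals form when [J] > cs4 (solubility = 0.420 mM, k = 0.00660 s⁻¹)

In the flask, dissolved J has a half-life of 2.4 min by the L step at 2.66 min, against 8.0 min for E by the same step. Half of the L turnover is done by 2.99 min and half of the crystallising by 5.46 min, and at 40 min X holds 18.8% of the 20.9% J.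

**A neighbour.** The number holds no c_D, so at c_D = 80 mM it again stops D at 61.6%. That flask gives D 63.8% and J 14.5%.

The runs stem from a simulated flask with constants of no real substance.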